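## Retrosynthetic overview
1. Final operations: the C10 ester comes from the free C10 alcohol and 4-methoxybenzoyl chloride, and the C2 ketone from a protected C2 alcohol that is carried through the synthesis.
2. The seven-membered ring is formed second, by ring-closing metathesis (C8=C9) of a cyclopentane that carries two cis alkenyl arms on C1 and C5.
3. The C5 carbinol comes from 3-methylbut-3-enylmagnesium bromide adding to a C5 cyclopentanone anti to isopropyl; the ketone is unmasked from an exocyclic methylidene.
4. Key disconnection C1–C10: intermolecular Nozaki–Hiyama carbonyl allylation of acrolein by a cyclopentenylmethyl bromide, which sets C1 and C10 together.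
5. The five-membered ring is formed first, by ozonolysis and intramolecular aldol ring contraction of a silyl ether made from (R)-carvone, which supplies C4 and a C2–O control centre.

Convention used below: daucane numbering, with C1 = C(CH3) ring fusion, C2 = C=O, C3 = CH2, C4 = CH(iPr), C5 = C(OH) ring fusion, C6 and C7 = CH2, C8 = C(CH3)=, C9 = CH=, C10 = CH–O. The β face carries CH3, OH and iPr; the α face is the opposite one. TBS = tert-butyldimethylsilyl, PMB = 4-methoxybenzyl.

## Route

Step 1
Reactants: 1 (R)-(−)-carvone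
Product: 2 (5R)-2-methyl-5-(propan-2-yl)cyclohex-2-en-1-one [(R)-carvotanacetone]
Conditions: H2 (1 atm), RhCl(PPh3)3 (cat.), toluene, rt
Reagents that add atoms: none
Why: Wilkinson hydrogenation saturates only the unhindered 1,1-disubstituted isopropenyl alkene and touches neither the conjugated trisubstituted enone nor the stereocentre that becomes C4 (R).

Step 2
Reactants: 2 (R)-carvotanacetone
Product: 3 (1R,5R)-2-methyl-5-(propan-2-yl)cyclohex-2-en-1-ol [cis-carvotanacetol]
Conditions: NaBH4, CeCl3·7H2O, MeOH, −78 → 0 °C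
Reagents that add atoms: none
Why: In this Luche 1,2-reduction, hydride adds axially to the half-chair with equatorial isopropyl, giving the (1R) alcohol cis to isopropyl, which is the later C2 oxygen and the control element for C1.

Step 3
Reactants: 3 cis-carvotanacetol
Product: 4 tert-butyl{[(1R,5R)-2-methyl-5-(propan-2-yl)cyclohex-2-en-1-yl]oxy}dimethylsilane
Conditions: TBSCl, imidazole, DMF, rt
Reagents that add atoms: tert-butyldimethylsilyl chloride, CC(C)(C)[Si](C)(C)Cl
Why: Silyl ether formation (Corey protocol) masks the C2 oxygen with a group that survives ozone, hydride, divalent chromium and Grignard reagents, and no stereocentre is affected.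

Step 4
Reactants: 4 TBS ether of cis-carvotanacetol
Product: 6 (3S,5R)-5-(TBS-oxy)-6-oxo-3-(propan-2-yl)heptanal, via secondary ozonide 5 (not isolated)
Conditions: O3, CH2Cl2, −78 °C; then Me2S, −78 °C → rt
Reagents that add atoms: ozone, [O-][O+]=O
Why: Ozonolysis (Criegee mechanism) with reductive work-up cleaves the only alkene to the 1,6-keto aldehyde, and both stereocentres stay unchanged in space (the 3S label reflects only a change in CIP priorities).

Step 5
Reactants: 6 keto aldehyde
Product: 7 (3R,5R)-3-(TBS-oxy)-2-methyl-5-(propan-2-yl)cyclopent-1-ene-1-carbaldehyde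
Conditions: piperidine (cat.), AcOH (cat.), toluene, 80 °C, −H2O
Reagents that add atoms: none
Why: In this amine-catalysed intramolecular aldol condensation (5-enolexo), the aldehyde enamine attacks the methyl ketone and loss of water gives the tetrasubstituted enal, the ring contraction known for the limonene-derived keto aldehyde, with both stereocentres retained.

Step 6
Reactants: 7 cyclopentene carbaldehyde
Product: 8 [(3R,5R)-3-(TBS-oxy)-2-methyl-5-(propan-2-yl)cyclopent-1-en-1-yl]methanol
Conditions: NaBH4, CeCl3·7H2O, MeOH, 0 °C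
Reagents that add atoms: none
Why: Luche 1,2-reduction of the hindered enal gives the primary allylic alcohol without conjugate reduction, and no stereocentre changes.

Step 7
Reactants: 8 allylic alcohol
Product: 9 tert-butyl{[(1R,4R)-3-(bromomethyl)-2-methyl-4-(propan-2-yl)cyclopent-2-en-1-yl]oxy}dimethylsilane
Conditions: CBr4, PPh3, CH2Cl2, −20 → 0 °C
Reagents that add atoms: tetrabromomethane, BrC(Br)(Br)Br
Why: The Appel reaction displaces the oxyphosphonium group by SN2 at the primary allylic carbon under neutral conditions that the silyl ether tolerates.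

Step 8 (key step)
Reactants: 9 allylic bromide; 10 acrolein
Product: 12 (1R)-1-[(1S,3R,5R)-5-(TBS-oxy)-1-methyl-2-methylidene-3-(propan-2-yl)cyclopentyl]prop-2-en-1-ol, via allylchromium dichloride 11 (not isolated)
Conditions: CrCl2 (3 equiv), THF, 0 °C → rt; then H2O
Reagents that add atoms: none
Why: In this Nozaki–Hiyama carbonyl allylation, the allylchromium adds to the acrolein carbonyl through its γ-carbon (C1) in a chair-like six-membered transition state on the α face, anti to the C2 silyloxy and C4 isopropyl groups (sets quaternary C1), while the equatorial vinyl group and the ring-fixed alkene geometry (CH3 cis to CH2Cr) place the new OH syn to CH3 and set C10 as R.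

Step 9
Reactants: 12 homoallylic alcohol
Product: 13 tert-butyl({(1R,2S,4R)-2-{(1R)-1-[(4-methoxybenzyl)oxy]prop-2-en-1-yl}-2-methyl-3-methylidene-4-(propan-2-yl)cyclopentyl}oxy)dimethylsilane
Conditions: NaH, PMBCl, Bu4NI (cat.), DMF, 0 °C → rt
Reagents that add atoms: 4-methoxybenzyl chloride, COc1ccc(CCl)cc1
Why: Williamson etherification protects C10–OH orthogonally to the TBS group, and the trans arrangement of the C10 arm and the silyloxy group on the ring disfavours silyl migration.

Step 10
Reactants: 13 PMB ether
Product: 15 (2S,3R,5R)-3-(TBS-oxy)-2-{(1R)-1-[(4-methoxybenzyl)oxy]prop-2-en-1-yl}-2-methyl-5-(propan-2-yl)cyclopentan-1-one, via spiro ozonide 14 (not isolated)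
Conditions: O3 (to the Sudan Red 7B end point), CH2Cl2, −78 °C; then Me2S, −78 °C → rt
Reagents that add atoms: ozone, [O-][O+]=O
Why: This ozonolysis is chemoselective because the electron-richer 1,1-disubstituted methylidene reacts much faster than the monosubstituted vinyl group deactivated by its allylic oxygen, and the neutral conditions do not epimerise C4, now α to the ketone.

Step 11
Reactants: 16 3-methylbut-3-en-1-ol
Product: 17 4-bromo-2-methylbut-1-ene
Conditions: CBr4, PPh3, CH2Cl2, 0 °C; distil
Reagents that add atoms: tetrabromomethane, BrC(Br)(Br)Br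
Why: The Appel reaction converts the primary alcohol into the bromide by SN2 without acid, so the 1,1-disubstituted alkene is not touched.

Step 12
Reactants: 15 cyclopentanone; 17 4-bromo-2-methylbut-1-ene
Product: 19 (1S,2S,3R,5R)-3-(TBS-oxy)-2-{(1R)-1-[(4-methoxybenzyl)oxy]prop-2-en-1-yl}-2-methyl-1-(3-methylbut-3-en-1-yl)-5-(propan-2-yl)cyclopentan-1-ol, via 3-methylbut-3-enylmagnesium bromide 18 (not isolated)
Conditions: 17, Mg, THF, 40 °C; then add to 15, CeCl3, THF, −78 → 0 °C; then H2O
Reagents that add atoms: none
Why: CeCl3-promoted Grignard 1,2-addition (Imamoto conditions) suppresses enolisation and reduction of the hindered ketone, and the nucleophile enters on the α face next to C4–H, opposite to isopropyl, CH3 and silyloxy, which sets C5 (S) with OH cis to isopropyl and the new arm cis to the C10 arm.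

Step 13
Reactants: 19 diene
Product: 20 (1R,3R,3aS,8R,8aS)-1-(TBS-oxy)-8-[(4-methoxybenzyl)oxy]-6,8a-dimethyl-3-(propan-2-yl)-2,3,4,5,8,8a-hexahydroazulen-3a(1H)-ol
Conditions: second-generation Grubbs catalyst (5 mol %), CH2Cl2 (2 mM), 40 °C
Reagents that add atoms: none
Why: Ring-closing metathesis of the two cis arms joins the vinyl and 1,1-disubstituted alkenes into the trisubstituted C8=C9 cycloheptene, whose ring geometry is necessarily cis, and no stereocentre is involved.

Step 14
Reactants: 20 bicyclic silyl ether
Product: 21 (1R,3R,3aS,8R,8aR)-8-[(4-methoxybenzyl)oxy]-6,8a-dimethyl-3-(propan-2-yl)-2,3,4,5,8,8a-hexahydroazulene-1,3a(1H)-diol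
Conditions: Bu4NF, THF, 50 °C; then H2O
Reagents that add atoms: none
Why: Fluoride-induced desilylation is run here because the molecule holds no base-labile group, so the hindered neopentyl silyl ether can be forced off safely (the 8aR label reflects only a change in CIP priorities).

Step 15
Reactants: 21 diol
Product: 22 (3R,3aS,8R,8aR)-3a-hydroxy-8-[(4-methoxybenzyl)oxy]-6,8a-dimethyl-3-(propan-2-yl)-3,3a,4,5,8,8a-hexahydroazulen-1(2H)-one
Conditions: Dess–Martin periodinane, CH2Cl2, rt
Reagents that add atoms: none
Why: Dess–Martin oxidation converts the only secondary alcohol into the C2 ketone under near-neutral conditions, so the tertiary β-hydroxy ketone does not undergo retro-aldol cleavage, and quaternary C1 rules out elimination.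

Step 16
Reactants: 22 PMB ether
Product: 23 (3R,3aS,8R,8aR)-3a,8-dihydroxy-6,8a-dimethyl-3-(propan-2-yl)-3,3a,4,5,8,8a-hexahydroazulen-1(2H)-one
Conditions: DDQ, CH2Cl2/H2O (18:1), 0 °C
Reagents that add atoms: none
Why: Oxidative PMB cleavage (hydride abstraction by DDQ, then hydrolysis) frees C10–OH with retention, and the trans-1,3 relation to C5–OH prevents acetal formation.

Step 17
Reactants: 23 diol ketone; 24 4-methoxybenzoyl chloride
Product: 25 (3R,3aS,8R,8aR)-3a-hydroxy-6,8a-dimethyl-1-oxo-3-(propan-2-yl)-1,2,3,3a,4,5,8,8a-octahydroazulen-8-yl 4-methoxybenzoate (target)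
Conditions: Et3N, DMAP (cat.), CH2Cl2, rt → 40 °C
Reagents that add atoms: none
Why: DMAP-catalysed acylation (nucleophilic catalysis) esterifies only the secondary allylic C10–OH with retention, because the tertiary C5–OH is too hindered to react.

## Compound list
1 | (R)-(−)-carvone | CC1=CC[C@H](CC1=O)C(C)=C | starting material
2 | (R)-carvotanacetone | CC1=CC[C@H](CC1=O)C(C)C | intermediate
3 | (1R,5R)-cis-carvotanacetol | CC1=CC[C@H](C[C@H]1O)C(C)C | intermediate
4 | TBS ether of 3 | CC1=CC[C@H](C[C@H]1O[Si](C)(C)C(C)(C)C)C(C)C | intermediate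
5 | secondary ozonide of 4 (1,2,4-trioxolane across the former alkene, both bridgehead epimers) | CC12OOC(O1)C[C@H](C[C@H]2O[Si](C)(C)C(C)(C)C)C(C)C | intermediate
6 | (3S,5R)-5-(TBS-oxy)-6-oxo-3-(propan-2-yl)heptanal | CC(=O)[C@H](O[Si](C)(C)C(C)(C)C)C[C@@H](CC=O)C(C)C | intermediate
7 | (3R,5R)-3-(TBS-oxy)-2-methyl-5-(propan-2-yl)cyclopent-1-ene-1-carbaldehyde | O=CC1=C(C)[C@H](O[Si](C)(C)C(C)(C)C)C[C@@H]1C(C)C | intermediate
8 | [(3R,5R)-3-(TBS-oxy)-2-methyl-5-(propan-2-yl)cyclopent-1-en-1-yl]methanol | OCC1=C(C)[C@H](O[Si](C)(C)C(C)(C)C)C[C@@H]1C(C)C | intermediate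
9 | (1R,4R)-allylic bromide derived from 8 | BrCC1=C(C)[C@H](O[Si](C)(C)C(C)(C)C)C[C@@H]1C(C)C | intermediate
10 | acrolein | C=CC=O | starting material
11 | {[(3R,5R)-3-(TBS-oxy)-2-methyl-5-(propan-2-yl)cyclopent-1-en-1-yl]methyl}chromium dichloride (trivalent chromium) | Cl[Cr](Cl)CC1=C(C)[C@H](O[Si](C)(C)C(C)(C)C)C[C@@H]1C(C)C | intermediate
12 | (1R)-1-[(1S,3R,5R)-5-(TBS-oxy)-1-methyl-2-methylidene-3-(propan-2-yl)cyclopentyl]prop-2-en-1-ol | C=C[C@@H](O)[C@@]1(C)[C@H](O[Si](C)(C)C(C)(C)C)C[C@H](C(C)C)C1=C | intermediate
13 | PMB ether of 12 | C=C[C@@H](OCc2ccc(OC)cc2)[C@@]1(C)[C@H](O[Si](C)(C)C(C)(C)C)C[C@H](C(C)C)C1=C | intermediate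
14 | spiro ozonide of 13 at C5 (both spiro epimers) | C=C[C@@H](OCc2ccc(OC)cc2)[C@@]1(C)[C@H](O[Si](C)(C)C(C)(C)C)C[C@H](C(C)C)C12OCOO2 | intermediate
15 | (2S,3R,5R)-cyclopentanone (C5 ketone) with a (1R)-PMB-oxyallyl arm | C=C[C@@H](OCc2ccc(OC)cc2)[C@@]1(C)[C@H](O[Si](C)(C)C(C)(C)C)C[C@H](C(C)C)C1=O | intermediate
16 | 3-methylbut-3-en-1-ol | C=C(C)CCO | starting material
17 | 4-bromo-2-methylbut-1-ene | C=C(C)CCBr | intermediate
18 | 3-methylbut-3-enylmagnesium bromide | C=C(C)CC[Mg]Br | intermediate
19 | (1S,2S,3R,5R)-tertiary cyclopentanol carrying both alkenyl arms | C=C[C@@H](OCc2ccc(OC)cc2)[C@@]1(C)[C@H](O[Si](C)(C)C(C)(C)C)C[C@H](C(C)C)[C@@]1(O)CCC(C)=C | intermediate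
20 | (1R,3R,3aS,8R,8aS)-hexahydroazulen-3a-ol with 1-OTBS and 8-OPMB | COc1ccc(CO[C@@H]2C=C(C)CC[C@]3(O)[C@@H](C(C)C)C[C@@H](O[Si](C)(C)C(C)(C)C)[C@]23C)cc1 | intermediate
21 | (1R,3R,3aS,8R,8aR)-1,3a-diol with 8-OPMB | COc1ccc(CO[C@@H]2C=C(C)CC[C@]3(O)[C@@H](C(C)C)C[C@@H](O)[C@]23C)cc1 | intermediate
22 | (3R,3aS,8R,8aR)-3a-hydroxy-1-ketone with 8-OPMB | COc1ccc(CO[C@@H]2C=C(C)CC[C@]3(O)[C@@H](C(C)C)CC(=O)[C@]23C)cc1 | intermediate
23 | (3R,3aS,8R,8aR)-3a,8-dihydroxy-1-ketone | O[C@@H]1C=C(C)CC[C@]2(O)[C@@H](C(C)C)CC(=O)[C@]12C | intermediate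
24 | 4-methoxybenzoyl chloride | COc1ccc(C(=O)Cl)cc1 | starting material
25 | CNP0246512.1 | COc1ccc(C(=O)O[C@@H]2C=C(C)CC[C@]3(O)[C@@H](C(C)C)CC(=O)[C@]23C)cc1 | target

## Step count and risks
Total steps: 17. Longest linear sequence: 16 (steps 1–10 and 12–17; step 11 is a side branch).

**Step 8 (key allylation).**
- Risks: the hindered γ-carbon could react slowly, so that attack through the CH2 terminus competes. The organochromium could lose silanolate. The C10 selectivity could be modest.
- Fallback: replace the reductive one-pot coupling by an isolable, configurationally fixed boron reagent. It sets out from 9.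
- B2pin2 with Pd2(dba)3 (2.5 mol %, zerovalent palladium) in THF at 60 °C gives the pinacol allylboronate F1, which is purified.
- F1 is then stirred with acrolein 10 in toluene at rt to 50 °C. Only the closed chair transition state through C1 is open to it, and boron does not trigger elimination of the silyloxy group.
- Aqueous triethanolamine work-up brings the sequence back to the route at 12.

**Step 10 (selective ozonolysis).**
- Risks: over-oxidation of the vinyl group or of the PMB ring.
- Fallback: use a stoichiometric electrophilic oxidant followed by glycol-type cleavage. It sets out from 13.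
- mCPBA (1.05 equiv, NaHCO3, CH2Cl2, 0 °C) epoxidises only the more nucleophilic methylidene to the spiro-epoxide F2. Its oxygen is expected on the α face, and this configuration is of no consequence.
- H5IO6 in THF/H2O at 0 °C then cleaves F2, and the sequence comes back to the route at 15.

**Step 12 (addition to the very hindered ketone).**
- Risks: no reaction, enolisation with C4 epimerisation, or β-hydride reduction.
- Fallback: deliver C6 first as the smallest possible nucleophile and attach the rest of the chain afterwards. It sets out from 15.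
- Me3SI and NaH in DMSO/THF (Corey–Chaykovsky methylenation, CH2 entering on the α face) give the spiro-epoxide F3 with its oxygen on the β face.
- 2-Methylallylmagnesium chloride with CuI (10 mol %) in THF at −30 °C opens F3 at the CH2 carbon, and the sequence comes back to the route at 19.

## Further compounds
F1 | step 8 | 2-{[(3R,5R)-3-(TBS-oxy)-2-methyl-5-(propan-2-yl)cyclopent-1-en-1-yl]methyl}-4,4,5,5-tetramethyl-1,3,2-dioxaborolane | CC1(C)OB(CC2=C(C)[C@H](O[Si](C)(C)C(C)(C)C)C[C@@H]2C(C)C)OC1(C)C
F2 | step 10 | spiro-epoxide of 13 at C5 (5R, oxygen on the α face) | C=C[C@@H](OCc2ccc(OC)cc2)[C@@]1(C)[C@H](O[Si](C)(C)C(C)(C)C)C[C@H](C(C)C)[C@]12CO2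
F3 | step 12 | spiro-epoxide from 15 at C5 (5S, oxygen on the β face) | C=C[C@@H](OCc2ccc(OC)cc2)[C@@]1(C)[C@H](O[Si](C)(C)C(C)(C)C)C[C@H](C(C)C)[C@@]12CO2
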